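(Its constants were chosen freely; the run is a simulation.)

A small charge of starting material meets its partner here by way of a solid reagent that enters solution with a time constant of 66.7 min, so I reckon with the partner actually met, not the partner charged.

    starting material + partner ⇌ intermediate B (K1 = 680 M⁻¹, k1 = 0.18 M⁻¹ min⁻¹, Ea1 = 84.0 kJ mol⁻¹, ΔH1 = 31.0 kJ mol⁻¹)
    crystals ⇌ product, rate k2*(cs2 - [product]) while solid is left; crystals form when [product] > cs2 (cs2 = 8.1 mM, k2 = 0.085 min⁻¹)
    starting material + partner ⇌ product (K3 = 1500 M⁻¹, k3 = 0.20 M⁻¹ min⁻¹, Ea3 = 85.0 kJ mol⁻¹, ΔH3 = 0 kJ mol⁻¹)
    solid reagent ⇌ partner, rate k4*(cs4 - [partner]) while solid is left; crystals form when [partner] > cs4 (cs4 = 10 mM, k4 = 0.015 min⁻¹)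
    starting material + partner ⇌ intermediate A (K5 = 72 M⁻¹, k5 = 0.33 M⁻¹ min⁻¹, Ea5 = 84.0 kJ mol⁻¹, ΔH5 = −4.00 kJ mol⁻¹)
    (constants at 60 °C)

| flask | starting material | solid reagent | temperature | time | remark |
|---|---|---|---|---|---|
| autumn | 20 mM | 0.950 equiv | 45 °C | 3.0 h |  |
| winter | 20 mM | 0.950 equiv |  | 3.0 h | at 75 °C until 50 min, from then on at 45 °C |
| dusk | 20 mM | 0.950 equiv | 60 °C | 3.0 h |  |
| spring | 20 mM | 0.950 equiv | 75 °C | 3.0 h |  |

- product is meant together with its crystals
- solid, in amounts per volume of the solution: crystals, solid reagent
- all constants are for 60 °C and move with temperature by the activation energies and enthalpies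
- at the start none of the solid reagent is in solution

- the flask that comes out highest in amount of product, in percent of the starting material charged, or "all alike" when all lie within 1.5 percentage points (autumn / winter / dusk / spring / all alike)
- product at the end, in percent of the starting material charged, autumn
- product at the end, in percent of the starting material charged, winter
- product at the end, in percent of the starting material charged, dusk
- product at the end, in percent of the starting material charged, spring

I reckon dusk, whose temperature is the one the constants are given for. With nothing consuming it, dissolved partner climbs towards 10 mM, and the time average of that curve over 3.0 h, 6.55 mM, is what I carry as the ceiling mean partner. No activation energy is given for dissolving, so I use this figure at each temperature, and the solid charge of 19.0 mM exceeds the solubility, so the charge covers that curve. Product cannot form faster than the direct step does at full starting material, which caps dusk at 23.6%.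

The hand can tighten this. The parallel steps from the same pair have summed constants of 0.710 M⁻¹ min⁻¹, and product takes a share, the selectivity, of 28.2%. Starting material then falls pseudo-first-order at the ceiling mean partner, which lowers the upper figure to 16.0%, provided the intermediates do not run back.

For the lower figure, consumption at full starting material has the coefficient 0.0142 min⁻¹, about as fast as dissolving. Partner therefore relaxes at 0.0292 min⁻¹ towards 5.14 mM, and that rising curve averages 4.16 mM, which gives 11.6%. Even the dusk cap stays below the 40.5% at which crystals start.

The forecast names spring as highest, with 4.3% for autumn, 9% for winter, 13% for dusk and 26% for spring, on the ground that “the hotter flask gives more product”. Its dusk figure lies inside my bracket, under the upper figure.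

The flasks give 4.54% in autumn, 8.78% in winter, 12.9% in dusk and 26.2% in spring, so spring stands highest, and dusk lies inside the bracket. For autumn I take the slowing of the direct step from dusk as roughly the square root of 15, the factor by which the step to intermediate A speeds up from the coldest to the hottest flask, that step's activation energy lying 1.00 kJ mol⁻¹ below the direct step's, and the ceiling mean partner then gives an estimated cap of 6.00%, above what autumn gives. In winter at 3.00 h, partner is made 1.69 times faster than it is used up, each step taken net, with 29.0% of the solid reagent's charge still undissolved.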